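## Retrosynthetic overview

Germacrane numbering is used (ring C1–C10; lactone O1–C6, C7–C11(=C13)–C12). The esters at O3 and O8 go on last; the ten-membered carbocycle is closed second, at C2–C3, by a Nozaki–Hiyama–Kishi reaction of an E-vinyl iodide with a Z-enal.
The γ-lactone is the first ring: one copper-catalysed operation stitches CO2 between C11 (as alkenyl–B(pin)) and C6 (as allylic phosphate), forming C11–C12 and O1–C6.
The open-chain precursor comes from a three-component union (allene + Z-enal + B2(pin)2) that forms C6–C7 syn and installs the C11–B bond; the invertive lactonisation then turns syn into the trans-lactone.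
The allene half is built from an ynone (C10 by asymmetric allylboration, C8 by asymmetric allenylboration); the enal half takes its Z-C4=C5 alkene from a butenolide ring.
Enabling feature: the lactone C12(=O)–O1 is a CO2 unit held between C11, an sp2 carbon that can carry boron, and C6, an sp3 carbon allylic to C4=C5 and γ to C12; a carboxylate made at C11 therefore closes the five-membered ring at C6 by 5-exo-tet displacement with inversion.

Key step: step 12

Remark: the antipodes of the chiral catalysts in steps 1 and 10 are those expected from the accepted closed transition-state models; each is a free choice, and the mirror-image catalyst would be taken if the sense of induction were opposite. The catalyst antipode in step 5 is also a free choice, and the one that furnishes 9 is used.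

## Route

Step 1
Reactants: 1 4-(trimethylsilyl)but-3-yn-2-one; 2 diisopropyl allylboronate
Product: 3 (R)-3-methyl-1-(trimethylsilyl)hex-5-en-1-yn-3-ol
Conditions: (S)-3,3′-Br2-BINOL (15 mol%), PhCF3/PhMe, −35 °C; aq. NaHCO3
Reagents that add atoms: none
Why: Chiral-diol-catalysed asymmetric allylboration of a ketone: the BINOL exchanges onto boron and the allyl group is delivered through a closed chair transition state that tells the slim alkynyl arm from the methyl group, so the catalyst should set C10 as R.

Step 2
Reactants: 3 (R)-3-methyl-1-(trimethylsilyl)hex-5-en-1-yn-3-ol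
Product: 4 (R)-3-methylhex-5-en-1-yn-3-ol
Conditions: K2CO3 (cat.), MeOH, 0 °C to rt
Reagents that add atoms: none
Why: Base-catalysed methanolysis of the C(sp)–Si bond (protodesilylation of an alkynylsilane) should free the terminal alkyne without touching the carbinol centre.

Step 3
Reactants: 4 (R)-3-methylhex-5-en-1-yn-3-ol
Product: 6 (1E,3R)-1-iodo-3-methylhexa-1,5-dien-3-ol, via vinylstannane 5 (not isolated)
Conditions: Bu3SnH, PdCl2(PPh3)2 (2 mol%), THF, 0 °C to rt; then I2, CH2Cl2, 0 °C
Reagents that add atoms: iodine, II (tributyltin hydride, CCCC[SnH](CCCC)CCCC, leaves tin only in 5)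
Why: Palladium-catalysed syn-hydrostannation should place tin on the unhindered terminal carbon of the tertiary propargylic alcohol (alkyne chosen over the allyl alkene), and iododestannylation proceeds with retention, which fixes the E-vinyl iodide.

Step 4
Reactants: 6 (1E,3R)-1-iodo-3-methylhexa-1,5-dien-3-ol
Product: 7 (3R,4E)-3-hydroxy-5-iodo-3-methylpent-4-enal
Conditions: OsO4 (2 mol%), NaIO4, 2,6-lutidine, dioxane/H2O, rt
Reagents that add atoms: sodium periodate, [Na+].[O-]I(=O)(=O)=O (source of the aldehyde oxygen, relayed by OsO4)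
Why: Lemieux–Johnson cleavage: OsO4 should dihydroxylate the electron-richer monosubstituted alkene in preference to the iodine-deactivated, neopentylic vinyl iodide, NaIO4 cleaves the diol, and the lutidine buffer keeps the β-hydroxy aldehyde from dehydrating.

Step 5
Reactants: 7 (3R,4E)-3-hydroxy-5-iodo-3-methylpent-4-enal; 8 propargylboronic acid pinacol ester
Product: 9 (1E,3R,5R)-1-iodo-3-methylocta-1,6,7-triene-3,5-diol
Conditions: TRIP phosphoric acid (10 mol%; enantiomer chosen for the required C8 configuration), 4 Å molecular sieves, PhMe, −30 °C; aq. work-up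
Reagents that add atoms: none
Why: Chiral-phosphoric-acid-catalysed allenylboration: the propargyl boronate adds in the SE2′ sense through a six-membered chair transition state held by the acid, which should give the α-allenic alcohol and set C8 as R by catalyst control (1,3-anti to C10).

Step 6
Reactants: 9 (1E,3R,5R)-1-iodo-3-methylocta-1,6,7-triene-3,5-diol
Product: 10 (1E,3R,5R)-1-iodo-3-methyl-3,5-bis(triethylsilyloxy)octa-1,6,7-triene
Conditions: Et3SiOTf (2.5 equiv), 2,6-lutidine, CH2Cl2, −78 to 0 °C
Reagents that add atoms: triethylsilyl triflate, CC[Si](CC)(CC)OS(=O)(=O)C(F)(F)F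
Why: A silyl triflate with a hindered base silylates both the secondary and the tertiary hydroxyl (silyl ether formation), which removes every proton source before the copper step.

Step 7
Reactants: 11 4-methylfuran-2(5H)-one
Product: 12 (2Z)-4-hydroxy-N-methoxy-N,3-dimethylbut-2-enamide
Conditions: MeNH(OMe)·HCl, AlMe3, CH2Cl2, 0 °C to rt; aq. potassium sodium tartrate
Reagents that add atoms: N,O-dimethylhydroxylamine hydrochloride, CNOC.Cl
Why: Weinreb aminolysis of a lactone: the aluminium amide should attack the acyl carbon (the β,β-disubstituted alkene resists conjugate addition), and the ring-derived Z geometry of C4=C5 is kept.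

Step 8
Reactants: 12 (2Z)-4-hydroxy-N-methoxy-N,3-dimethylbut-2-enamide
Product: 13 (2Z)-N-methoxy-N,3-dimethyl-4-(triethylsilyloxy)but-2-enamide
Conditions: Et3SiCl, imidazole, CH2Cl2, 0 °C
Reagents that add atoms: chlorotriethylsilane, CC[Si](Cl)(CC)CC
Why: Silylation of the primary allylic alcohol blocks relactonisation and gives the one silyl ether that step 13 can later oxidise directly.

Step 9
Reactants: 13 (2Z)-N-methoxy-N,3-dimethyl-4-(triethylsilyloxy)but-2-enamide
Product: 14 (2Z)-3-methyl-4-(triethylsilyloxy)but-2-enal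
Conditions: iBu2AlH, THF, −78 °C; aq. potassium sodium tartrate
Reagents that add atoms: none
Why: Hydride reduction of a Weinreb amide stops at the aldehyde through the stable five-membered aluminium chelate, and the cold neutral work-up should keep the Z-enal.

Step 10
Reactants: 10 (1E,3R,5R)-1-iodo-3-methyl-3,5-bis(triethylsilyloxy)octa-1,6,7-triene; 14 (2Z)-3-methyl-4-(triethylsilyloxy)but-2-enal; 15 bis(pinacolato)diboron
Product: 16 (2Z,4R,5R,6R,8R,9E)-10-iodo-2,8-dimethyl-5-[1-(4,4,5,5-tetramethyl-1,3,2-dioxaborolan-2-yl)ethenyl]-1,6,8-tris(triethylsilyloxy)deca-2,9-dien-4-ol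
Conditions: CuCl (5 mol%), (S,S)-Ph-BPE (6 mol%), NaOtBu (20 mol%), THF, 0 °C to rt; aq. NH4Cl
Reagents that add atoms: none
Why: Copper-catalysed borylative allene–aldehyde coupling: the ligated Cu–B(pin) adds across the terminal C=C of the allene anti to the C8 substituent to give a (Z)-2-boryl-allylcopper, which adds at its γ-carbon to the aldehyde through a chair transition state, so C6–C7 should form syn, the bisphosphine (matched with the C8 silyloxy centre) selects the (6R,7R) pair, and the alkenyl–B(pin) needed for step 12 is installed.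

Step 11
Reactants: 16 the syn homoallylic alcohol of step 10
Product: 17 diethyl (2Z,4R,5S,6R,8R,9E)-10-iodo-2,8-dimethyl-5-[1-(4,4,5,5-tetramethyl-1,3,2-dioxaborolan-2-yl)ethenyl]-1,6,8-tris(triethylsilyloxy)deca-2,9-dien-4-yl phosphate
Conditions: ClP(O)(OEt)2, N-methylimidazole, CH2Cl2, 0 °C to rt
Reagents that add atoms: diethyl chlorophosphate, CCOP(=O)(Cl)OCC
Why: O-Phosphorylation of the secondary allylic alcohol (nucleophilic catalysis) takes place at oxygen, so C6 keeps its configuration and gains a leaving group.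

Step 12
Reactants: 17 the allylic diethyl phosphate of step 11; 18 carbon dioxide
Product: 20 (4R,5S)-4-[(1R,3R,4E)-5-iodo-3-methyl-1,3-bis(triethylsilyloxy)pent-4-en-1-yl]-3-methylidene-5-[(1Z)-2-methyl-3-(triethylsilyloxy)prop-1-en-1-yl]oxolan-2-one, via potassium carboxylate 19 (not isolated)
Conditions: (IPr)CuCl (10 mol%; IPr = 1,3-bis(2,6-diisopropylphenyl)imidazol-2-ylidene), KOtBu (1.1 equiv), CO2 (1 atm), THF, 65 °C
Reagents that add atoms: none
Why: Proposed new method: the alkenyl–B(pin) of 17 is transmetalated to (IPr)Cu–OtBu, the alkenylcopper inserts CO2 (C11–C12), and the carboxylate, released as potassium salt 19, displaces the allylic diethyl phosphate at C6 from the rear (O1–C6); the closest known reaction types are the carbene–copper-catalysed carboxylation of alkenylboronic esters with CO2 and the invertive SN2 lactonisation of carboxylates that carry a γ-leaving group. The five-membered lactone closes in the 5-exo-tet mode. C6 is the only stereocentre made, and it is fixed by Walden inversion of the (6R)-phosphate set in steps 10 and 11, which turns the syn adduct into the trans C6/C7 lactone of the target. The step needs the carboxylate to attack C6 and not C4 (SN2′), and the alkenylcopper to take CO2 and not the phosphate: the two-atom tether C7–C11 allows only the five-membered closure at C6, and an intramolecular SN2′ by the alkenylcopper would be an endo closure through the allyl unit while CO2 is present in large excess. tert-Butoxide is held as KO2COtBu under CO2, so the silyl ethers, the phosphate and the vinyl iodide should survive.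

Step 13
Reactants: 20 the seco lactone of step 12
Product: 21 (2Z)-3-{(2S,3R)-3-[(1R,3R,4E)-5-iodo-3-methyl-1,3-bis(triethylsilyloxy)pent-4-en-1-yl]-4-methylidene-5-oxooxolan-2-yl}-2-methylprop-2-enal
Conditions: (COCl)2, DMSO, CH2Cl2, −78 to −40 °C; Et3N, −78 to 0 °C
Reagents that add atoms: none
Why: Swern oxidation of a primary triethylsilyl ether: the activated sulfoxide and the HCl it carries should cleave only the unhindered primary allylic silyl ether and oxidise it to the aldehyde in the same operation, the secondary and tertiary silyl ethers being too hindered.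

Step 14
Reactants: 21 the seco Z-enal of step 13
Product: 22 (3S,6S,7R,8R,10R)-3-hydroxy-8,10-bis(triethylsilyloxy)germacra-1(2)E,4Z,11(13)-trien-12,6-olide
Conditions: CrCl2 (8 equiv), NiCl2 (2 mol% of Cr), DMSO/THF, 0.002 M, rt
Reagents that add atoms: none
Why: Nozaki–Hiyama–Kishi macrocyclisation: nickel-catalysed insertion into the vinyl iodide, transfer to chromium and 1,2-addition to the enal should close the ten-membered ring under high dilution with both alkene geometries retained; the C3 carbinol is set by substrate control in the ring-closing transition state (the rigid trans-lactone and the Z-alkene leave the outer face of the enal open), 3S being the expected but least secure outcome.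

Step 15
Reactants: 22 the macrocyclic C3 alcohol of step 14
Product: 23 (3S,6S,7R,8R,10R)-3-acetoxy-8,10-bis(triethylsilyloxy)germacra-1(2)E,4Z,11(13)-trien-12,6-olide
Conditions: Ac2O, pyridine, DMAP (cat.), CH2Cl2, 0 °C
Reagents that add atoms: acetic anhydride, CC(=O)OC(C)=O
Why: DMAP-catalysed acetylation of the only free hydroxyl (secondary, bis-allylic) leaves the C3 configuration untouched.

Step 16
Reactants: 23 the C3 acetate of step 15
Product: 24 (3S,6S,7S,8R,10R)-3-acetoxy-8,10-dihydroxygermacra-1(2)E,4Z,11(13)-trien-12,6-olide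
Conditions: HF·pyridine, pyridine, THF, 0 °C to rt
Reagents that add atoms: none
Why: Buffered fluoride desilylation should cleave the secondary and tertiary triethylsilyl ethers without ionising the bis-allylic acetate or opening the lactone.

Step 17
Reactants: 24 the 8,10-diol of step 16; 25 angelic acid
Product: 27 (3S,6S,7S,8R,10R)-3-acetoxy-8-angeloyloxy-10-hydroxygermacra-1(2)E,4Z,11(13)-trien-12,6-olide (target CNP0181631.2), via mixed anhydride 26 (not isolated)
Conditions: 25, 2,4,6-Cl3C6H2COCl, Et3N, PhMe, rt; then 24, 75 °C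
Reagents that add atoms: none
Why: Yamaguchi-type esterification without DMAP: the mixed anhydride should be attacked at its unhindered angeloyl carbonyl by the secondary C8 hydroxyl only (the tertiary C10 hydroxyl does not react), and the absence of a nucleophilic catalyst keeps the Z geometry of the angelate.

## Compound list

1 | 4-(trimethylsilyl)but-3-yn-2-one | CC(=O)C#C[Si](C)(C)C | starting material
2 | diisopropyl allylboronate | C=CCB(OC(C)C)OC(C)C | starting material
3 | (R)-3-methyl-1-(trimethylsilyl)hex-5-en-1-yn-3-ol | C=CC[C@@](C)(O)C#C[Si](C)(C)C | intermediate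
4 | (R)-3-methylhex-5-en-1-yn-3-ol | C=CC[C@@](C)(O)C#C | intermediate
5 | (1E,3R)-3-methyl-1-(tributylstannyl)hexa-1,5-dien-3-ol | C=CC[C@@](C)(O)/C=C/[Sn](CCCC)(CCCC)CCCC | intermediate (not isolated)
6 | (1E,3R)-1-iodo-3-methylhexa-1,5-dien-3-ol | C=CC[C@@](C)(O)/C=C/I | intermediate
7 | (3R,4E)-3-hydroxy-5-iodo-3-methylpent-4-enal | O=CC[C@@](C)(O)/C=C/I | intermediate
8 | propargylboronic acid pinacol ester (4,4,5,5-tetramethyl-2-(prop-2-yn-1-yl)-1,3,2-dioxaborolane) | C#CCB1OC(C)(C)C(C)(C)O1 | starting material
9 | (1E,3R,5R)-1-iodo-3-methylocta-1,6,7-triene-3,5-diol | C=C=C[C@H](O)C[C@@](C)(O)/C=C/I | intermediate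
10 | (1E,3R,5R)-1-iodo-3-methyl-3,5-bis(triethylsilyloxy)octa-1,6,7-triene | C=C=C[C@H](O[Si](CC)(CC)CC)C[C@@](C)(O[Si](CC)(CC)CC)/C=C/I | intermediate
11 | 4-methylfuran-2(5H)-one | CC1=CC(=O)OC1 | starting material
12 | (2Z)-4-hydroxy-N-methoxy-N,3-dimethylbut-2-enamide | CON(C)C(=O)/C=C(/C)CO | intermediate
13 | (2Z)-N-methoxy-N,3-dimethyl-4-(triethylsilyloxy)but-2-enamide | CON(C)C(=O)/C=C(/C)CO[Si](CC)(CC)CC | intermediate
14 | (2Z)-3-methyl-4-(triethylsilyloxy)but-2-enal | O=C/C=C(/C)CO[Si](CC)(CC)CC | intermediate
15 | bis(pinacolato)diboron | CC1(C)OB(B2OC(C)(C)C(C)(C)O2)OC1(C)C | starting material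
16 | (2Z,4R,5R,6R,8R,9E)-10-iodo-2,8-dimethyl-5-[1-(4,4,5,5-tetramethyl-1,3,2-dioxaborolan-2-yl)ethenyl]-1,6,8-tris(triethylsilyloxy)deca-2,9-dien-4-ol (C6 epimeric to the target, C6/C7 syn) | CC[Si](CC)(CC)OC/C(C)=C\[C@@H](O)[C@@H](C(=C)B1OC(C)(C)C(C)(C)O1)[C@H](O[Si](CC)(CC)CC)C[C@@](C)(O[Si](CC)(CC)CC)/C=C/I | intermediate
17 | diethyl (2Z,4R,5S,6R,8R,9E)-10-iodo-2,8-dimethyl-5-[1-(4,4,5,5-tetramethyl-1,3,2-dioxaborolan-2-yl)ethenyl]-1,6,8-tris(triethylsilyloxy)deca-2,9-dien-4-yl phosphate | CC[Si](CC)(CC)OC/C(C)=C\[C@@H](OP(=O)(OCC)OCC)[C@@H](C(=C)B1OC(C)(C)C(C)(C)O1)[C@H](O[Si](CC)(CC)CC)C[C@@](C)(O[Si](CC)(CC)CC)/C=C/I | intermediate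
18 | carbon dioxide | O=C=O | starting material
19 | potassium 2-[(2Z,4R,5S,6R,8R,9E)-4-(diethoxyphosphoryloxy)-10-iodo-2,8-dimethyl-1,6,8-tris(triethylsilyloxy)deca-2,9-dien-5-yl]prop-2-enoate | CC[Si](CC)(CC)OC/C(C)=C\[C@@H](OP(=O)(OCC)OCC)[C@@H](C(=C)C(=O)[O-])[C@H](O[Si](CC)(CC)CC)C[C@@](C)(O[Si](CC)(CC)CC)/C=C/I.[K+] | intermediate (not isolated)
20 | (4R,5S)-4-[(1R,3R,4E)-5-iodo-3-methyl-1,3-bis(triethylsilyloxy)pent-4-en-1-yl]-3-methylidene-5-[(1Z)-2-methyl-3-(triethylsilyloxy)prop-1-en-1-yl]oxolan-2-one | C=C1C(=O)O[C@@H](/C=C(/C)CO[Si](CC)(CC)CC)[C@@H]1[C@H](O[Si](CC)(CC)CC)C[C@@](C)(O[Si](CC)(CC)CC)/C=C/I | intermediate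
21 | (2Z)-3-{(2S,3R)-3-[(1R,3R,4E)-5-iodo-3-methyl-1,3-bis(triethylsilyloxy)pent-4-en-1-yl]-4-methylidene-5-oxooxolan-2-yl}-2-methylprop-2-enal | C=C1C(=O)O[C@@H](/C=C(/C)C=O)[C@@H]1[C@H](O[Si](CC)(CC)CC)C[C@@](C)(O[Si](CC)(CC)CC)/C=C/I | intermediate
22 | (3S,6S,7R,8R,10R)-3-hydroxy-8,10-bis(triethylsilyloxy)germacra-1(2)E,4Z,11(13)-trien-12,6-olide | C=C1C(=O)O[C@H]2/C=C(/C)[C@@H](O)/C=C/[C@](C)(O[Si](CC)(CC)CC)C[C@@H](O[Si](CC)(CC)CC)[C@H]12 | intermediate
23 | (3S,6S,7R,8R,10R)-3-acetoxy-8,10-bis(triethylsilyloxy)germacra-1(2)E,4Z,11(13)-trien-12,6-olide | C=C1C(=O)O[C@H]2/C=C(/C)[C@@H](OC(C)=O)/C=C/[C@](C)(O[Si](CC)(CC)CC)C[C@@H](O[Si](CC)(CC)CC)[C@H]12 | intermediate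
24 | (3S,6S,7S,8R,10R)-3-acetoxy-8,10-dihydroxygermacra-1(2)E,4Z,11(13)-trien-12,6-olide | C=C1C(=O)O[C@H]2/C=C(/C)[C@@H](OC(C)=O)/C=C/[C@](C)(O)C[C@@H](O)[C@H]12 | intermediate
25 | angelic acid ((2Z)-2-methylbut-2-enoic acid) | C/C=C(/C)C(=O)O | starting material
26 | angelic 2,4,6-trichlorobenzoic anhydride | C/C=C(/C)C(=O)OC(=O)c1c(Cl)cc(Cl)cc1Cl | intermediate (not isolated)
27 | (3S,6S,7S,8R,10R)-3-acetoxy-8-angeloyloxy-10-hydroxygermacra-1(2)E,4Z,11(13)-trien-12,6-olide (CNP0181631.2) | C=C1C(=O)O[C@H]2/C=C(/C)[C@@H](OC(C)=O)/C=C/[C@](C)(O)C[C@@H](OC(=O)/C(C)=C\C)[C@H]12 | target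

## Step count and risks

Total step count: 17. Longest linear sequence: 14 steps (steps 1–6, then 10–17); the enal branch (steps 7–9) joins at step 10.

Steps most likely to fail:

1. Step 12 (proposed new method). Boron-to-copper transfer at the hindered 1,1-disubstituted alkenylboronate may be slow, so that the allylic phosphate ionises (loss of stereospecificity at C6) or eliminates before the carboxylate exists; the alkenylcopper may also be consumed by substitution at the phosphate or at the vinyl iodide instead of CO2 capture. Fallback with known chemistry, setting out from 16 and omitting the phosphate: copper-catalysed carboxylation of the free alcohol ((IPr)CuCl, KOtBu 2.2 equiv, CO2, THF, 65 °C; citric acid work-up) should give the hydroxy acid F1. An intramolecular Mitsunobu lactonisation (PPh3, DIAD, THF, 0 °C) then activates the C6 hydroxyl and closes the ring with inversion, and the route is rejoined at 20.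

2. Step 10. The copper boryl may add to the enal (1,2 or conjugate) or to the vinyl iodide, the allylcopper may lose the neighbouring silyloxy group by β-elimination, or catalyst and C8 centre may be mismatched in facial selectivity. Fallback setting out from 10: platinum-catalysed diboration of the terminal allene C=C (Pt(dba)2, PCy3, B2(pin)2, PhMe, 50 °C) should give the (Z)-2-boryl allylboronate F2. Chiral-phosphoric-acid-catalysed allylboration of 14 with it (the TRIP enantiomer chosen for the configuration of 16, PhMe, −30 °C; aqueous work-up) passes through the same chair transition state (Z reagent, syn adduct) without any copper species, and the route is rejoined at 16.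

3. Step 14. Facial selectivity at C3 in the ring-closing addition may be poor or reversed, and ring strain may let oligomerisation compete with ten-membered ring closure. Fallback setting out from 21: the chromium-mediated closure is run without regard to C3, and the mixture of 22 and its 3-epimer F3 is oxidised with Dess–Martin periodinane to the cross-conjugated dienone F4. Reagent-controlled 1,2-reduction ((R)-Me-CBS, catecholborane, PhMe, −78 °C, the α-methylalkenyl arm acting as the large group) should then give the 3S alcohol, and the route is rejoined at 22.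

Further compounds

F1 | step 12 | 2-[(2Z,4R,5R,6R,8R,9E)-4-hydroxy-10-iodo-2,8-dimethyl-1,6,8-tris(triethylsilyloxy)deca-2,9-dien-5-yl]prop-2-enoic acid | CC[Si](CC)(CC)OC/C(C)=C\[C@@H](O)[C@@H](C(=C)C(=O)O)[C@H](O[Si](CC)(CC)CC)C[C@@](C)(O[Si](CC)(CC)CC)/C=C/I
F2 | step 10 | (2Z,4R,6R,7E)-8-iodo-6-methyl-1,2-bis(4,4,5,5-tetramethyl-1,3,2-dioxaborolan-2-yl)-4,6-bis(triethylsilyloxy)octa-2,7-diene | CC1(C)OB(C/C(B2OC(C)(C)C(C)(C)O2)=C\[C@H](O[Si](CC)(CC)CC)C[C@@](C)(O[Si](CC)(CC)CC)/C=C/I)OC1(C)C
F3 | step 14 | (3R,6S,7R,8R,10R)-3-hydroxy-8,10-bis(triethylsilyloxy)germacra-1(2)E,4Z,11(13)-trien-12,6-olide | C=C1C(=O)O[C@H]2/C=C(/C)[C@H](O)/C=C/[C@](C)(O[Si](CC)(CC)CC)C[C@@H](O[Si](CC)(CC)CC)[C@H]12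
F4 | step 14 | (6S,7R,8R,10R)-3-oxo-8,10-bis(triethylsilyloxy)germacra-1(2)E,4Z,11(13)-trien-12,6-olide | C=C1C(=O)O[C@H]2/C=C(/C)C(=O)/C=C/[C@](C)(O[Si](CC)(CC)CC)C[C@@H](O[Si](CC)(CC)CC)[C@H]12
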